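**Retrosynthetic overview**
- The enal is unmasked last from a dimethyl acetal. The E,E,E-triene is closed at the CH=C(CH3)–CH=CH bond by hydrozirconation of a pent-3-ynyl arm and Negishi coupling with a C11 chlorodiene.
- The Z-configured exocyclic alkene comes from methyl coupling on an enol triflate whose geometry is fixed in the ring-forming step.
- Key step and only ring: titanocene-mediated reductive opening of a Sharpless epoxy alcohol gives a tertiary radical that closes the cyclohexane 6-endo onto a trisubstituted enone. The bond formed joins the quaternary carbon to the ring CH, and the enolate end is caught as the triflate.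
- The acyclic precursor comes from a B-alkyl Suzuki coupling of an α-iodoenone (two C5 pieces) with a dienol made by anti-carbomagnesiation of but-2-yn-1-ol.
- The carbinol centre is set by the asymmetric epoxidation; the quaternary centre, the ring CH and the alkene geometry follow from the radical step.

Assumption: 5-bromopent-2-yne, methyl 4-oxobutanoate and lithium acetylide–ethane-1,2-diamine complex are taken as commercial.

**Step 1**
Reactants: 1 1,1-dimethoxypropan-2-one; 2 methyl 4-oxobutanoate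
Product: 6 methyl (4E)-7,7-dimethoxy-6-oxohept-4-enoate, via lithium enolate 3 (not isolated), via lithium aldolate 4 (not isolated), via mesylate 5 (not isolated)
Conditions: LiN(i-Pr)2, THF, −78 °C; 2, −78 °C; then MsCl, Et3N, −78 °C → rt
Reagents that add atoms: none
Why: Directed lithium-enolate aldol addition of the methyl ketone (the acetal side has no enolisable CH2) followed by E1cB loss of mesylate gives the E-enone, and cold mesylation outruns lactonisation of the aldolate onto the ester.

**Step 2**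
Reactants: 6 methyl (4E)-7,7-dimethoxy-6-oxohept-4-enoate
Product: 7 methyl (4Z)-5-iodo-7,7-dimethoxy-6-oxohept-4-enoate
Conditions: I2, pyridine, DMAP (cat.), CH2Cl2, rt
Reagents that add atoms: iodine, II
Why: Johnson-type α-iodination of an enone (amine conjugate addition, iodination of the enolate, elimination) gives the α-iodoenone with the chain still trans to the acyl group.

**Step 3**
Reactants: 8 but-2-yn-1-ol; 9 5-bromopent-2-yne; 10 bromoethene
Product: 14 (2Z)-3-methyl-2-(pent-3-yn-1-yl)penta-2,4-dien-1-ol, via pent-3-ynylmagnesium bromide 11 (not isolated), via bromomagnesium alkoxide 12 (not isolated), via oxamagnesacycle 13 (not isolated)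
Conditions: Mg, THF (9 → 11); 8 added to 11 (2.5 equiv), CuI (10 mol%), THF, reflux; then 10, Pd(PPh3)4 (5 mol%), rt; aq. work-up
Reagents that add atoms: none
Why: Duboudin–Fallis anti-carbomagnesiation of a propargylic alcohol puts the Grignard carbon on C-2 and leaves a five-membered oxamagnesacycle, whose C–Mg bond undergoes Kumada coupling with retention, so CH2OH ends cis to the vinyl group.

**Step 4**
Reactants: 14 (2Z)-3-methyl-2-(pent-3-yn-1-yl)penta-2,4-dien-1-ol; 7 methyl (4Z)-5-iodo-7,7-dimethoxy-6-oxohept-4-enoate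
Product: 16 methyl (4E,8Z)-5-(2,2-dimethoxyacetyl)-9-(hydroxymethyl)-8-methyltetradeca-4,8-dien-12-ynoate, via alkylborane 15 (not isolated)
Conditions: 9-BBN-H (1.3 equiv), THF, 0 °C → rt; then 7, Pd(dppf)Cl2 (5 mol%), AsPh3, Cs2CO3, DMF/H2O, rt
Reagents that add atoms: none
Why: 9-BBN hydroborates only the terminal vinyl group (anti-Markovnikov; tetrasubstituted alkene and internal alkyne untouched), and the B-alkyl Suzuki–Miyaura coupling with the α-iodoenone keeps the enone geometry (ester arm cis to the new CH2).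

**Step 5**
Reactants: 16 methyl (4E,8Z)-5-(2,2-dimethoxyacetyl)-9-(hydroxymethyl)-8-methyltetradeca-4,8-dien-12-ynoate
Product: 17 methyl (4E)-5-(2,2-dimethoxyacetyl)-7-[(2S,3R)-3-(hydroxymethyl)-2-methyl-3-(pent-3-yn-1-yl)oxiran-2-yl]hept-4-enoate
Conditions: Ti(OiPr)4 (10 mol%), D-(−)-diethyl tartrate (12 mol%), t-BuOOH, 4 Å MS, CH2Cl2, −20 °C
Reagents that add atoms: tert-butyl hydroperoxide, CC(C)(C)OO
Why: Sharpless asymmetric epoxidation of the tetrasubstituted allylic alcohol; the D-(−)-tartrate delivers oxygen to the face opposite to that used by the natural ester (which gives 2S,3S-epoxides from E-allylic alcohols), making the methyl-bearing carbinol carbon S, while the electron-poor enone is inert.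

**Step 6**
Reactants: 17 methyl (4E)-5-(2,2-dimethoxyacetyl)-7-[(2S,3R)-3-(hydroxymethyl)-2-methyl-3-(pent-3-yn-1-yl)oxiran-2-yl]hept-4-enoate
Product: 21 methyl 3-[(1R,2S,3S,6E)-6-[2,2-dimethoxy-1-(trifluoromethanesulfonyloxy)ethylidene]-3-hydroxy-2-(hydroxymethyl)-3-methyl-2-(pent-3-yn-1-yl)cyclohexyl]propanoate, via sodium alkoxide 18 (not isolated), via titanacycle radical 19 (not isolated), via titanium enolate 20 (not isolated)
Conditions: NaH (1.0 equiv), THF, 0 °C; added to (C5H5)2TiCl [from (C5H5)2TiCl2 (2.5 equiv), Mn dust, THF], −20 °C → rt; then PhNTf2 (1.5 equiv), DMPU, rt; aq. NH4Cl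
Reagents that add atoms: N-phenylbis(trifluoromethanesulfonimide), O=S(=O)(N(c1ccccc1)S(=O)(=O)C(F)(F)F)C(F)(F)F
Why: Proposed new method: a Nugent–RajanBabu-type opening by trivalent titanium bound to the alkoxide cleaves the C–O bond next to the carbinol arm (as in the known 1,3-diol-forming openings of 2,3-epoxy alcohols) and gives a tertiary radical inside a six-membered dioxatitanacycle, which adds 6-endo to the enone β-carbon through a chair in which the E-alkene forces the ester arm axial, the small titanoxy group rather than methyl takes the syn-axial site on the carbinol carbon, and the titanacycle then holds the CH2O arm equatorial with pentynyl axial, so CH2OH, OH and the ester arm end on one face; a second equivalent of trivalent titanium reduces the α-keto radical to an enolate that keeps the s-trans enone geometry (oxygen cis to the ring CH2) and is O-triflated in the aprotic flask – the cyclisation is the known titanocene epoxide–enone radical cyclisation, while triflation of the titanium enolate is new and modelled on O-silylation of titanium enolates and PhNTf2 capture of conjugate-addition enolates.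

**Step 7**
Reactants: 21 the enol triflate from step 6
Product: 22 methyl 3-[(1R,2S,3S,6Z)-6-(1,1-dimethoxypropan-2-ylidene)-3-hydroxy-2-(hydroxymethyl)-3-methyl-2-(pent-3-yn-1-yl)cyclohexyl]propanoate
Conditions: MeZnCl (4 equiv), Pd(dppf)Cl2 (5 mol%), THF, 50 °C
Reagents that add atoms: methylzinc chloride, C[Zn]Cl
Why: Negishi coupling of the enol triflate with retention puts methyl cis to the ring CH2 and leaves the acetal carbon cis to the ring CH, which is the Z arrangement of the future enal.

**Step 8**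
Reactants: 22 the methyl ester from step 7
Product: 23 (1S,2S,3R,4Z)-4-(1,1-dimethoxypropan-2-ylidene)-2-(hydroxymethyl)-3-(3-hydroxypropyl)-1-methyl-2-(pent-3-yn-1-yl)cyclohexan-1-ol
Conditions: LiAlH4, THF, 0 °C; NaOH work-up
Reagents that add atoms: none
Why: Hydride reduction of the methyl ester to the primary alcohol; acetal, internal alkyne and tetrasubstituted alkene are inert.

**Step 9**
Reactants: 24 5-bromo-2-methylpent-2-ene; 25 lithium acetylide–ethane-1,2-diamine complex
Product: 26 6-methylhept-5-en-1-yne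
Conditions: DMSO, 10 °C → rt
Reagents that add atoms: none
Why: SN2 alkylation of lithium acetylide by the primary homoallylic bromide.

**Step 10**
Reactants: 26 6-methylhept-5-en-1-yne; 27 (E)-1,2-dichloroethene
Product: 29 (1E,3E)-1-chloro-4,8-dimethylnona-1,3,7-triene, via alkenylalane 28 (not isolated)
Conditions: Me3Al (2 equiv), (C5H5)2ZrCl2 (20 mol%), CH2Cl2, 0 °C → rt; then 27 (5 equiv), Pd(PPh3)4 (5 mol%), THF, rt
Reagents that add atoms: trimethylaluminium, C[Al](C)C
Why: Negishi zirconium-catalysed syn-carboalumination (methyl to the internal carbon) gives the E-alkenylalane, and palladium-catalysed monocoupling with excess E-dichloroethene proceeds with retention at both partners.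

**Step 11**
Reactants: 23 the triol acetal from step 8; 29 (1E,3E)-1-chloro-4,8-dimethylnona-1,3,7-triene
Product: 31 (1S,2S,3R,4Z)-4-(1,1-dimethoxypropan-2-ylidene)-2-(hydroxymethyl)-3-(3-hydroxypropyl)-1-methyl-2-[(3E,5E,7E)-4,8,12-trimethyltrideca-3,5,7,11-tetraen-1-yl]cyclohexan-1-ol, via alkenylzirconocene 30 (not isolated)
Conditions: (C5H5)2Zr(H)Cl (5.5 equiv), THF, rt → 50 °C; then 29, ZnCl2 (20 mol%), Pd[P(t-Bu)3]2 (5 mol%), THF, 50 °C; aq. NH4Cl
Reagents that add atoms: none
Why: Syn-hydrozirconation of the methyl-capped alkyne settles zirconium on the methyl-bearing carbon after equilibration (about 9:1 expected; the minor isomer is removed after coupling), and Negishi coupling through a zinc shuttle joins the alkenes with retention to the E,E,E-triene, the three hydroxyls being carried as zirconium alkoxides.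

**Step 12**
Reactants: 31 the triene acetal from step 11
Product: 32 (2Z)-2-[(2R,3S,4S)-4-hydroxy-3-(hydroxymethyl)-2-(3-hydroxypropyl)-4-methyl-3-[(3E,5E,7E)-4,8,12-trimethyltrideca-3,5,7,11-tetraen-1-yl]cyclohexylidene]propanal
Conditions: PPTS (cat.), acetone/H2O (10:1), rt
Reagents that add atoms: water, O
Why: Mild acid hydrolysis of the allylic dimethyl acetal frees the enal without isomerising the tetrasubstituted alkene or the triene.

**Compound list**
1 | 1,1-dimethoxypropan-2-one | CC(=O)C(OC)OC | starting material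
2 | methyl 4-oxobutanoate | COC(=O)CCC=O | starting material
3 | lithium 3,3-dimethoxyprop-1-en-2-olate | [Li]OC(=C)C(OC)OC | intermediate
4 | methyl 4-(lithiooxy)-7,7-dimethoxy-6-oxoheptanoate | COC(=O)CCC(O[Li])CC(=O)C(OC)OC | intermediate
5 | methyl 7,7-dimethoxy-4-(methanesulfonyloxy)-6-oxoheptanoate | COC(=O)CCC(OS(C)(=O)=O)CC(=O)C(OC)OC | intermediate
6 | methyl (4E)-7,7-dimethoxy-6-oxohept-4-enoate | COC(=O)CC/C=C/C(=O)C(OC)OC | intermediate
7 | methyl (4Z)-5-iodo-7,7-dimethoxy-6-oxohept-4-enoate | COC(=O)CC/C=C(\I)C(=O)C(OC)OC | intermediate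
8 | but-2-yn-1-ol | CC#CCO | starting material
9 | 5-bromopent-2-yne | CC#CCCBr | starting material
10 | bromoethene | C=CBr | starting material
11 | pent-3-yn-1-ylmagnesium bromide | CC#CCC[Mg]Br | intermediate
12 | bromomagnesium but-2-yn-1-olate | CC#CCO[Mg]Br | intermediate
13 | 3-methyl-4-(pent-3-yn-1-yl)-2,5-dihydro-1,2-oxamagnesole | CC#CCCC1=C(C)[Mg]OC1 | intermediate
14 | (2Z)-3-methyl-2-(pent-3-yn-1-yl)penta-2,4-dien-1-ol | OC/C(=C(/C)C=C)CCC#CC | intermediate
15 | (2Z)-5-(9-borabicyclo[3.3.1]nonan-9-yl)-3-methyl-2-(pent-3-yn-1-yl)pent-2-en-1-ol | OC/C(=C(/C)CCB1C2CCCC1CCC2)CCC#CC | intermediate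
16 | methyl (4E,8Z)-5-(2,2-dimethoxyacetyl)-9-(hydroxymethyl)-8-methyltetradeca-4,8-dien-12-ynoate | OC/C(=C(/C)CC/C(=C\CCC(=O)OC)C(=O)C(OC)OC)CCC#CC | intermediate
17 | methyl (4E)-5-(2,2-dimethoxyacetyl)-7-[(2S,3R)-3-(hydroxymethyl)-2-methyl-3-(pent-3-yn-1-yl)oxiran-2-yl]hept-4-enoate | OC[C@@]1(CCC#CC)O[C@@]1(C)CC/C(=C\CCC(=O)OC)C(=O)C(OC)OC | intermediate
18 | sodium alkoxide of 17 | [Na]OC[C@@]1(CCC#CC)O[C@@]1(C)CC/C(=C\CCC(=O)OC)C(=O)C(OC)OC | intermediate
19 | tertiary carbon radical in a 2,2-bis(cyclopentadienyl)-1,3-dioxa-2-titanacyclohexane (ring oxygens on the carbinol carbon and the CH2 arm; enone chain still open) | COC(=O)CC/C=C(\CC[C@]1(C)O[Ti](C2C=CC=C2)(C2C=CC=C2)OC[C]1CCC#CC)C(=O)C(OC)OC | intermediate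
20 | cyclised titanium enolate (chlorotitanocene on the enolate oxygen; the diol held as the titanacycle) | CC#CCC[C@@]1(CO3)[C@H](CCC(=O)OC)/C(=C(/O[Ti](Cl)(C2C=CC=C2)C2C=CC=C2)C(OC)OC)CC[C@]1(C)O[Ti]3(C2C=CC=C2)C2C=CC=C2 | intermediate
21 | methyl 3-[(1R,2S,3S,6E)-6-[2,2-dimethoxy-1-(trifluoromethanesulfonyloxy)ethylidene]-3-hydroxy-2-(hydroxymethyl)-3-methyl-2-(pent-3-yn-1-yl)cyclohexyl]propanoate | CC#CCC[C@@]1(CO)[C@H](CCC(=O)OC)/C(=C(/OS(=O)(=O)C(F)(F)F)C(OC)OC)CC[C@]1(C)O | intermediate
22 | methyl 3-[(1R,2S,3S,6Z)-6-(1,1-dimethoxypropan-2-ylidene)-3-hydroxy-2-(hydroxymethyl)-3-methyl-2-(pent-3-yn-1-yl)cyclohexyl]propanoate | CC#CCC[C@@]1(CO)[C@H](CCC(=O)OC)/C(=C(/C)C(OC)OC)CC[C@]1(C)O | intermediate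
23 | (1S,2S,3R,4Z)-4-(1,1-dimethoxypropan-2-ylidene)-2-(hydroxymethyl)-3-(3-hydroxypropyl)-1-methyl-2-(pent-3-yn-1-yl)cyclohexan-1-ol | CC#CCC[C@@]1(CO)[C@H](CCCO)/C(=C(/C)C(OC)OC)CC[C@]1(C)O | intermediate
24 | 5-bromo-2-methylpent-2-ene | CC(C)=CCCBr | starting material
25 | lithium acetylide–ethane-1,2-diamine complex | [Li]C#C.NCCN | starting material
26 | 6-methylhept-5-en-1-yne | CC(C)=CCCC#C | intermediate
27 | (E)-1,2-dichloroethene | Cl/C=C/Cl | starting material
28 | [(1E)-2,6-dimethylhepta-1,5-dien-1-yl]dimethylalumane | CC(C)=CCC/C(C)=C/[Al](C)C | intermediate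
29 | (1E,3E)-1-chloro-4,8-dimethylnona-1,3,7-triene | CC(C)=CCC/C(C)=C/C=C/Cl | intermediate
30 | E-alkenyl(chloro)zirconocene from 23, zirconium on the methyl-bearing alkene carbon, the three hydroxyls as chlorozirconocene alkoxides | Cl[Zr](C2C=CC=C2)(C2C=CC=C2)/C(C)=C/CC[C@@]1(CO[Zr](Cl)(C2C=CC=C2)C2C=CC=C2)[C@H](CCCO[Zr](Cl)(C2C=CC=C2)C2C=CC=C2)/C(=C(/C)C(OC)OC)CC[C@]1(C)O[Zr](Cl)(C2C=CC=C2)C2C=CC=C2 | intermediate
31 | (1S,2S,3R,4Z)-4-(1,1-dimethoxypropan-2-ylidene)-2-(hydroxymethyl)-3-(3-hydroxypropyl)-1-methyl-2-[(3E,5E,7E)-4,8,12-trimethyltrideca-3,5,7,11-tetraen-1-yl]cyclohexan-1-ol | CC(C)=CCC/C(C)=C/C=C/C(C)=C/CC[C@@]1(CO)[C@H](CCCO)/C(=C(/C)C(OC)OC)CC[C@]1(C)O | intermediate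
32 | (2Z)-2-[(2R,3S,4S)-4-hydroxy-3-(hydroxymethyl)-2-(3-hydroxypropyl)-4-methyl-3-[(3E,5E,7E)-4,8,12-trimethyltrideca-3,5,7,11-tetraen-1-yl]cyclohexylidene]propanal | CC(C)=CCC/C(C)=C/C=C/C(C)=C/CC[C@@]1(CO)[C@H](CCCO)/C(=C(/C)C=O)CC[C@]1(C)O | target

**Count**
Total steps: 12. Longest linear sequence: 9 (steps 1, 2, 4, 5, 6, 7, 8, 11, 12).

**Steps most likely to fail, with fallbacks**

Step 6. The risks are the face selectivity of the 6-endo closure, loss of enolate geometry by rotation of the α-keto radical before reduction, and the untested O-triflation of a titanium enolate. The fallback separates the radical step from the sulfonylation. It sets out from 17: the same sodium alkoxide and titanocene cyclisation is quenched with Me3SiCl/Et3N instead of PhNTf2, which gives methyl 3-[(1R,2S,3S,6E)-6-[2,2-dimethoxy-1-(trimethylsilyloxy)ethylidene]-3-methyl-2-(pent-3-yn-1-yl)-3-(trimethylsilyloxy)-2-[(trimethylsilyloxy)methyl]cyclohexyl]propanoate F1. The silyl enol ether is then opened with CsF in DME in the presence of PhNTf2, so a metal-free enolate is triflated as it forms, and brief K2CO3/MeOH removes the two alkyl silyl ethers. The route is rejoined at 21.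

Step 3. Primary alkyl Grignards add to propargylic alcohols less cleanly than allyl or vinyl reagents, and the one-flask Kumada coupling of the hindered oxamagnesacycle may stall. The fallback builds the tetrasubstituted alkene from a β-keto ester instead. It sets out from 9 and commercial methyl acetoacetate: alkylation (K2CO3, acetone) gives methyl 2-acetylhept-5-ynoate F2. Chelation-controlled triflation (aqueous LiOH, Tf2O, toluene) gives methyl (2Z)-2-(pent-3-yn-1-yl)-3-(trifluoromethanesulfonyloxy)but-2-enoate F3. Suzuki coupling with potassium vinyltrifluoroborate (Pd(dppf)Cl2, K2CO3) gives methyl (2Z)-3-methyl-2-(pent-3-yn-1-yl)penta-2,4-dienoate F4, and DIBAL-H reduction rejoins the route at 14.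

Step 11. The risks are incomplete regiocontrol in the hydrozirconation of a methyl/primary-alkyl alkyne on a triol, and the low reactivity of an alkenyl chloride. The fallback reverses the polarity of the coupling. It sets out from 23 and 29: hydrozirconation of 23 followed by iodine gives (1S,2S,3R,4Z)-4-(1,1-dimethoxypropan-2-ylidene)-2-(hydroxymethyl)-3-(3-hydroxypropyl)-2-[(3E)-4-iodopent-3-en-1-yl]-1-methylcyclohexan-1-ol F5, which is freed of its regioisomer at this stage. Miyaura borylation of 29 (Pd2(dba)3, XPhos, bis(pinacolato)diboron, KOAc) gives 2-[(1E,3E)-4,8-dimethylnona-1,3,7-trien-1-yl]-4,4,5,5-tetramethyl-1,3,2-dioxaborolane F6. Suzuki coupling of F5 with F6 (Pd(dppf)Cl2, aqueous K3PO4, THF) rejoins the route at 31.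

**Further compounds**
F1 | step 6 | methyl 3-[(1R,2S,3S,6E)-6-[2,2-dimethoxy-1-(trimethylsilyloxy)ethylidene]-3-methyl-2-(pent-3-yn-1-yl)-3-(trimethylsilyloxy)-2-[(trimethylsilyloxy)methyl]cyclohexyl]propanoate | CC#CCC[C@@]1(CO[Si](C)(C)C)[C@H](CCC(=O)OC)/C(=C(/O[Si](C)(C)C)C(OC)OC)CC[C@]1(C)O[Si](C)(C)C
F2 | step 3 | methyl 2-acetylhept-5-ynoate | CC#CCCC(C(C)=O)C(=O)OC
F3 | step 3 | methyl (2Z)-2-(pent-3-yn-1-yl)-3-(trifluoromethanesulfonyloxy)but-2-enoate | COC(=O)/C(CCC#CC)=C(/C)OS(=O)(=O)C(F)(F)F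
F4 | step 3 | methyl (2Z)-3-methyl-2-(pent-3-yn-1-yl)penta-2,4-dienoate | COC(=O)/C(CCC#CC)=C(/C)C=C
F5 | step 11 | (1S,2S,3R,4Z)-4-(1,1-dimethoxypropan-2-ylidene)-2-(hydroxymethyl)-3-(3-hydroxypropyl)-2-[(3E)-4-iodopent-3-en-1-yl]-1-methylcyclohexan-1-ol | I/C(C)=C/CC[C@@]1(CO)[C@H](CCCO)/C(=C(/C)C(OC)OC)CC[C@]1(C)O
F6 | step 11 | 2-[(1E,3E)-4,8-dimethylnona-1,3,7-trien-1-yl]-4,4,5,5-tetramethyl-1,3,2-dioxaborolane | CC(C)=CCC/C(C)=C/C=C/B1OC(C)(C)C(C)(C)O1
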